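Remark on the chemistry: the target has no stereocentre. Compounds 1, 4, 6 and 7 are taken as purchasable. The stereocentres of 10 and 12 are racemic and disappear within step 6.

## Analysis of the target

The target is a flavone. Ring A (C4a, C5, C6, C7, C8, C8a) is fused to the 4-pyranone ring C (O1, C2, C3, C4, C4a, C8a), and C2 carries ring B, a 4-hydroxyphenyl group. There is no stereocentre and no hindered axis, so the problem is one of substitution pattern only. Ring A is hexasubstituted: methoxy groups on C5, C6 and C8, a free hydroxyl on C7, the ring oxygen O1 on C8a and the C4 carbonyl on C4a. A fourth methoxy group sits on C3.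

The feature that the route uses is this: the four contiguous oxygen-bearing carbons C5–C6–C7–C8 are a C4O4 unit with the connectivity of squaric acid. The two remaining ring A carbons, C4a and C8a, are at the same time the enol ether double bond (C5=C6) of a 2-aryl-3-methoxy-4-pyranone.

Two things make the synthesis hard. First, a benzene ring with six different neighbours cannot be built by successive aromatic substitutions with dependable regiocontrol. Second, O7 must stay free while O5, O6 and O8 are methylated, although O7 (para to the C4 carbonyl through C4a) is the most acidic and most easily alkylated oxygen of a flavone.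

Sensitive points: ring A with free para oxygens at C5 and C8 is oxidised easily to a quinone; a 5-methoxy group peri to the carbonyl is cleaved by strong Lewis acids; the pyranone is opened by hard nucleophiles at C2.

## Retrosynthetic reasoning

**16 to 15.** The O–CH2Ph bonds at O7 and O4' are cut. Both phenols are carried as benzyl ethers because these survive base, an organolithium, heat and acid, and both fall in one hydrogenolysis at the end.

**15 to 14.** The three O–CH3 bonds at O5, O6 and O8 are cut. The forward step is an exhaustive methylation. Since O7 is blocked, the natural preference of a flavone for alkylation at O7 no longer matters.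

**14 to 10 (key disconnection).** Ring A is taken apart as a whole. The bond C5–C4a is cut, and C5, C6, C7 and C8 are folded back into the four-membered ring of cyclobutenone 10, whose carbinol carbon carries the pyranone through the future C8–C8a bond. This is chosen because one thermal operation on 10 then makes the complete hexasubstituted ring, with every oxygen already on its carbon, from a precursor that has no benzene ring A at all. The forward reaction has to open the cyclobutenone to a dienylketene, close it onto the pyranone carbon next to the carbonyl (future C4a) and aromatise. O6 is carried as a tert-butyl ether, removed by acid in the same flask.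

**10 to 5 and 8.** The bond C8–C8a is cut. Forward, 5 is metallated at C6 (next to the ring oxygen, the future C8a) and added to one carbonyl of squarate 8. Which carbonyl reacts decides which oxygen ends on C7. In 8 the two alkoxy groups are therefore made as different as possible: a small benzyloxy group (to become O7, kept) and a bulky tert-butoxy group (to become O6, replaced by methyl after step 6). Attack next to the small group puts the benzyloxy carbon beside the carbinol carbon, that is C7 beside C8.

**8 to 6 and 7.** One alkoxy C–O bond of the squarate is cut; forward, one tert-butoxy group of symmetric 6 is exchanged for the alkoxide of 7.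

**5 to 3 and 4, 3 to 2, 2 to 1.** The C2–C1' bond between rings C and B is cut (cross-coupling of bromide 3 with boronic acid 4). The C3 methoxy group comes from O-methylation of 2, and the bromine from bromination of 1 at the carbon activated by the enolic hydroxyl. This places the C3 methoxy and ring B before ring A exists, so the key step works on a small, fully defined partner.

## Alternatives that were turned down

**Alternative 1:** the textbook route. Ring C is disconnected at O1–C2 and C2–C3. Forward, the hexasubstituted ketone A1 undergoes an Allan–Robinson condensation (O-aroylation, acyl shift, cyclodehydration) with an activated 4-(benzyloxy)benzoic acid derivative to give 15.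
- It leaves the whole difficulty in the starting material: A1 is itself a hexasubstituted benzene, and needs about five arene steps, including a selective demethylation beside the acyl group in the presence of a benzyl ether.
- The chalcone and oxidative-cyclisation variant is worse, because a chalcone with a substituent at the 6'-position (here methoxy) tends to give the aurone instead of the flavonol.
- The key step makes two bonds of ring C and nothing of ring A.

**Alternative 2:** hidden mirror symmetry of ring A. If O1 is written as a methoxy group, C5/C8a and C6/C8 are equivalent, so a symmetric aryl unit can be used. Forward, ynone A2 undergoes an iodonium-induced demethylative 6-endo cyclisation to 3-iodoflavone A3, and a copper-mediated methoxylation at C3 then gives 15.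
- The key step forms only the O1–C2 bond.
- Ring A still has to be substituted position by position through successive directed metalations.
- The C3–O bond must be made on an α-iodo enone, where methoxide prefers addition at C2 and opening of ring C.
- The step count is no lower than that of the chosen route.

**Alternative 3:** ring A from the same squarate 8 and an open-chain β-lithiated 3-methoxyacrylate, by the same type of ring expansion. This would give salicylate A4; ring C would then be closed by Claisen condensation with an aryl methoxymethyl ketone and cyclodehydration to 15.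
- The ring expansion then delivers ring A alone, and four to five more steps are needed to reach the flavone.
- Two of three phenols must be methylated selectively while the chelated one is spared.
- The lithiated acrylate is prone to self-condensation.
- Annulating onto the preformed pyranone is more convergent.

Key step: step 6

## Route

**Step 1**
Reactants: 1 3-hydroxy-4H-pyran-4-one
Product: 2 2-bromo-3-hydroxy-4H-pyran-4-one
Conditions: NBS (1.0 equiv), MeCN, 0 °C to rt
Reagents that add atoms: N-bromosuccinimide, O=C1CCC(=O)N1Br
Why: Electrophilic bromination of an enol; the free 3-hydroxyl activates C2, the enol carbon next to O1, as in the halogenation of other 3-hydroxy-4-pyranones, and leaves C5 and C6 untouched for the annulation.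

**Step 2**
Reactants: 2 2-bromo-3-hydroxy-4H-pyran-4-one
Product: 3 2-bromo-3-methoxy-4H-pyran-4-one
Conditions: MeI, K2CO3, acetone, 50 °C
Reagents that add atoms: iodomethane, CI
Why: Williamson O-methylation of the acidic enolic hydroxyl with a mild carbonate base; it fixes the C3 methoxy group of the target at the start.

**Step 3**
Reactants: 3 2-bromo-3-methoxy-4H-pyran-4-one; 4 [4-(benzyloxy)phenyl]boronic acid
Product: 5 2-[4-(benzyloxy)phenyl]-3-methoxy-4H-pyran-4-one
Conditions: Pd(PPh3)4 (5 mol %), K2CO3, dioxane/H2O, 85 °C
Reagents that add atoms: none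
Why: Suzuki–Miyaura coupling; the C2–Br bond is a vinylogous acyl bromide and should add readily to the zerovalent palladium complex, and the carbonate base is too weak to open the pyranone.

**Step 4**
Reactants: 6 3,4-di-tert-butoxycyclobut-3-ene-1,2-dione (di-tert-butyl squarate); 7 benzyl alcohol
Product: 8 3-(benzyloxy)-4-(tert-butoxy)cyclobut-3-ene-1,2-dione
Conditions: 7 (1.0 equiv), KOtBu (5 mol %), THF, −20 to 0 °C
Reagents that add atoms: none
Why: Alkoxide-catalysed transesterification of a vinylogous ester by addition–elimination; the first exchange relieves the crowding of two neighbouring tert-butoxy groups and the single equivalent of 7 limits a second exchange, so the mixed ester should be the main product and is separated from recovered 6.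

**Step 5**
Reactants: 5 2-[4-(benzyloxy)phenyl]-3-methoxy-4H-pyran-4-one; 8 3-(benzyloxy)-4-(tert-butoxy)cyclobut-3-ene-1,2-dione
Product: 10 3-(benzyloxy)-4-{6-[4-(benzyloxy)phenyl]-5-methoxy-4-oxo-4H-pyran-2-yl}-2-(tert-butoxy)-4-hydroxycyclobut-2-en-1-one (racemic), via pyranyllithium 9 (not isolated)
Conditions: LiTMP (lithium 2,2,6,6-tetramethylpiperidide, 1.05 equiv), THF, −78 °C; then 8, −78 °C; aq. NH4Cl
Reagents that add atoms: none
Why: The hindered amide removes the most acidic ring hydrogen of 5, at C6 next to the ring oxygen (as in the C2 lithiation of chromones), and vinyllithium 9 adds 1,2 to a squarate carbonyl at low temperature, the usual first step of squarate annulations. The carbonyl flanked by C–OBn should react, because the tert-butyl group lies in the ring plane beside the other carbonyl and screens it; this puts OBn next to the carbinol carbon and OtBu next to the remaining carbonyl. The new carbinol stereocentre is racemic and is destroyed in step 6.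

**Step 6**
Reactants: 10 3-(benzyloxy)-4-{6-[4-(benzyloxy)phenyl]-5-methoxy-4-oxo-4H-pyran-2-yl}-2-(tert-butoxy)-4-hydroxycyclobut-2-en-1-one
Product: 14 7-(benzyloxy)-2-[4-(benzyloxy)phenyl]-5,6,8-trihydroxy-3-methoxy-4H-chromen-4-one, via dienylketene 11 (not isolated), via cyclohexadienone 12 (not isolated), via hydroquinone 13 (not isolated)
Conditions: toluene (degassed), 110 °C, argon; then CF3CO2H, rt
Reagents that add atoms: none
Why: Heating opens the cyclobutenone of 10 by conrotatory 4π electrocyclic cleavage of the bond between the carbonyl carbon and the carbinol carbon; the hydroxyl, a donor, rotates outward, so the pyranyl group turns inward and dienylketene 11 has the (Z) geometry needed for closure. 11 then undergoes a thermal disrotatory 6π electrocyclisation in which the ketene carbon bonds to the pyranone carbon next to the C4 carbonyl (the nucleophilic β-carbon of the ring enol ether), which forms the C5–C4a bond and closes ring A as cyclohexadienone 12. The hydrogen on C4a of 12 lies between two carbonyl groups and is lost by enolisation, which aromatises ring A to hydroquinone 13; the C4a stereocentre of 12 is transient and needs no control. The closest known reaction type is the Moore rearrangement of 4-alkenyl- and 4-heteroaryl-4-hydroxycyclobutenones to annulated hydroquinones, used here with a 4-oxopyranyl substituent. The step needs the ketene to close on carbon and not to be captured by the hydroxyl oxygen (furanone formation); the outward rotation of the hydroxyl and the enol ether character of the pyranone double bond should secure this. The oxygen pattern follows from the connectivity of 10 alone: the carbonyl carbon becomes C5, C–OtBu becomes C6, C–OBn becomes C7 and the carbinol carbon becomes C8. Trifluoroacetic acid added after cooling cleaves only the aryl tert-butyl ether at O6 by ionisation and leaves both benzyl ethers, to give 14, which is used at once under argon.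

**Step 7**
Reactants: 14 7-(benzyloxy)-2-[4-(benzyloxy)phenyl]-5,6,8-trihydroxy-3-methoxy-4H-chromen-4-one
Product: 15 7-(benzyloxy)-2-[4-(benzyloxy)phenyl]-3,5,6,8-tetramethoxy-4H-chromen-4-one
Conditions: MeI (excess), K2CO3, DMF, 40 °C, argon
Reagents that add atoms: iodomethane, CI
Why: Exhaustive Williamson methylation of the three phenols; the chelated 5-hydroxyl reacts last but does react with excess reagent and mild heating, and O7 and O4' are protected, so no selectivity is asked of the step.

**Step 8**
Reactants: 15 7-(benzyloxy)-2-[4-(benzyloxy)phenyl]-3,5,6,8-tetramethoxy-4H-chromen-4-one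
Product: 16 7-hydroxy-2-(4-hydroxyphenyl)-3,5,6,8-tetramethoxy-4H-chromen-4-one
Conditions: H2 (1 atm), 10% Pd/C (palladium on carbon), EtOAc/MeOH, rt
Reagents that add atoms: none
Why: Hydrogenolysis of both aryl benzyl ethers; the tetrasubstituted C2=C3 bond and the methyl ethers of a flavone are not reduced under these conditions.

## Compound list

1 | 3-hydroxy-4H-pyran-4-one | O=c1ccocc1O | starting material
2 | 2-bromo-3-hydroxy-4H-pyran-4-one | O=c1ccoc(Br)c1O | intermediate
3 | 2-bromo-3-methoxy-4H-pyran-4-one | COc1c(Br)occc1=O | intermediate
4 | [4-(benzyloxy)phenyl]boronic acid | OB(O)c1ccc(OCc2ccccc2)cc1 | starting material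
5 | 2-[4-(benzyloxy)phenyl]-3-methoxy-4H-pyran-4-one | COc1c(-c2ccc(OCc3ccccc3)cc2)occc1=O | intermediate
6 | 3,4-di-tert-butoxycyclobut-3-ene-1,2-dione | CC(C)(C)OC1=C(OC(C)(C)C)C(=O)C1=O | starting material
7 | benzyl alcohol | OCc1ccccc1 | starting material
8 | 3-(benzyloxy)-4-(tert-butoxy)cyclobut-3-ene-1,2-dione | CC(C)(C)OC1=C(OCc2ccccc2)C(=O)C1=O | intermediate
9 | {6-[4-(benzyloxy)phenyl]-5-methoxy-4-oxo-4H-pyran-2-yl}lithium | [Li]c1cc(=O)c(OC)c(-c2ccc(OCc3ccccc3)cc2)o1 | intermediate (not isolated)
10 | 3-(benzyloxy)-4-{6-[4-(benzyloxy)phenyl]-5-methoxy-4-oxo-4H-pyran-2-yl}-2-(tert-butoxy)-4-hydroxycyclobut-2-en-1-one (racemic) | O=C1C(OC(C)(C)C)=C(OCc2ccccc2)C1(O)c1cc(=O)c(OC)c(-c2ccc(OCc3ccccc3)cc2)o1 | intermediate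
11 | (3Z)-3-(benzyloxy)-4-{6-[4-(benzyloxy)phenyl]-5-methoxy-4-oxo-4H-pyran-2-yl}-2-(tert-butoxy)-4-hydroxybuta-1,3-dien-1-one | O=C=C(OC(C)(C)C)/C(OCc1ccccc1)=C(/O)c1cc(=O)c(OC)c(-c2ccc(OCc3ccccc3)cc2)o1 | intermediate (not isolated)
12 | 7-(benzyloxy)-2-[4-(benzyloxy)phenyl]-6-(tert-butoxy)-8-hydroxy-3-methoxy-4aH-chromene-4,5-dione (racemic) | COC1=C(c2ccc(OCc3ccccc3)cc2)OC2=C(O)C(OCc3ccccc3)=C(OC(C)(C)C)C(=O)C2C1=O | intermediate (not isolated)
13 | 7-(benzyloxy)-2-[4-(benzyloxy)phenyl]-6-(tert-butoxy)-5,8-dihydroxy-3-methoxy-4H-chromen-4-one | COc1c(-c2ccc(OCc3ccccc3)cc2)oc2c(O)c(OCc3ccccc3)c(OC(C)(C)C)c(O)c2c1=O | intermediate (not isolated)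
14 | 7-(benzyloxy)-2-[4-(benzyloxy)phenyl]-5,6,8-trihydroxy-3-methoxy-4H-chromen-4-one | COc1c(-c2ccc(OCc3ccccc3)cc2)oc2c(O)c(OCc3ccccc3)c(O)c(O)c2c1=O | intermediate
15 | 7-(benzyloxy)-2-[4-(benzyloxy)phenyl]-3,5,6,8-tetramethoxy-4H-chromen-4-one | COc1c(-c2ccc(OCc3ccccc3)cc2)oc2c(OC)c(OCc3ccccc3)c(OC)c(OC)c2c1=O | intermediate
16 | 7-hydroxy-2-(4-hydroxyphenyl)-3,5,6,8-tetramethoxy-4H-chromen-4-one | COc1c(O)c(OC)c2oc(-c3ccc(O)cc3)c(OC)c(=O)c2c1OC | target

## Step count and least certain steps

Total: 8 steps. Longest linear sequence: 7 steps (steps 1, 2, 3, 5, 6, 7, 8); step 4 is a one-step branch.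

**Step 6 (key step).** The most likely failures are capture of the ketene by an oxygen nucleophile instead of ring closure on carbon (a furanone if the hydroxyl rotates inward), slow closure onto the cross-conjugated pyranone double bond with loss of the tert-butyl group in the meantime, and air oxidation of the hydroquinone once it has formed. The fallback sets out from 10 and comes back at 15. It takes the hydroxyl out of the pericyclic step and moves the C8 methylation in front of it.
- 10 is O-methylated at the tertiary hydroxyl (MeI, Ag2O, MeCN) to the 4-methoxycyclobutenone F1, which has no hydroxyl to trap the ketene.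
- Thermolysis of F1 in toluene should give the 8-methoxy-5-hydroxy flavone F2, a chelated monophenol that is not air-sensitive.
- Trifluoroacetic acid removes the tert-butyl group to give the 5,6-dihydroxy flavone F3.
- The conditions of step 7 convert F3 into 15.

**Step 5.** The discrimination between the two squarate carbonyls rests on the bulk of one tert-butyl group and may be incomplete; the wrong adduct would carry the benzyloxy group to C6. A second risk is self-condensation of 9 with unmetallated 5. The fallback sets out from 5 (through 9) and comes back at 15. It removes the regiochemical question by using symmetric squarate 6, at the price of a longer endgame.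
- 9 adds to 6 to give the di-tert-butoxy adduct F4.
- Thermolysis gives the 6,7-di-tert-butoxy hydroquinone F5.
- MeI and K2CO3 give the 5,8-dimethyl ether F6.
- Trifluoroacetic acid gives the 6,7-diol F7.
- One equivalent of benzyl bromide with KHCO3 in DMF benzylates O7, the more acidic phenol (para to the C4 carbonyl), to give the 6-hydroxy-7-benzyloxy flavone F8.
- Methylation of F8 (MeI, K2CO3) gives 15.

**Step 4.** The exchange may run on to the dibenzyl ester or stop as a near-statistical mixture, because the second exchange is not strongly disfavoured. The fallback sets out from 6 and comes back at 8. It uses mono-saponification, which stops cleanly because the anion formed is deactivated: 6 with one equivalent of Bu4NOH in THF/water gives the tetrabutylammonium tert-butyl squarate salt F9, and O-alkylation of F9 with benzyl bromide in MeCN gives 8. Either terminal oxygen of the anion gives the same product.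

**Step 7.** The triol 14 has para-related free oxygens at C5 and C8 and may be oxidised to a quinone under basic conditions before methylation is complete; the chelated 5-hydroxyl may also react slowly. The fallback sets out from 14 and comes back at 15. It accepts the oxidation: 14 is oxidised on purpose (Ag2O, CH2Cl2) to the stable 6-hydroxy-5,8-quinone F10, and F10 is reductively methylated (Na2S2O4, then dimethyl sulfate, KOH, Bu4NBr, THF/water) to 15.

## Further compounds

F1 | step 6 | 3-(benzyloxy)-4-{6-[4-(benzyloxy)phenyl]-5-methoxy-4-oxo-4H-pyran-2-yl}-2-(tert-butoxy)-4-methoxycyclobut-2-en-1-one (racemic) | O=C1C(OC(C)(C)C)=C(OCc2ccccc2)C1(OC)c1cc(=O)c(OC)c(-c2ccc(OCc3ccccc3)cc2)o1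
F2 | step 6 | 7-(benzyloxy)-2-[4-(benzyloxy)phenyl]-6-(tert-butoxy)-5-hydroxy-3,8-dimethoxy-4H-chromen-4-one | COc1c(-c2ccc(OCc3ccccc3)cc2)oc2c(OC)c(OCc3ccccc3)c(OC(C)(C)C)c(O)c2c1=O
F3 | step 6 | 7-(benzyloxy)-2-[4-(benzyloxy)phenyl]-5,6-dihydroxy-3,8-dimethoxy-4H-chromen-4-one | COc1c(-c2ccc(OCc3ccccc3)cc2)oc2c(OC)c(OCc3ccccc3)c(O)c(O)c2c1=O
F4 | step 5 | 4-{6-[4-(benzyloxy)phenyl]-5-methoxy-4-oxo-4H-pyran-2-yl}-2,3-di-tert-butoxy-4-hydroxycyclobut-2-en-1-one (racemic) | O=C1C(OC(C)(C)C)=C(OC(C)(C)C)C1(O)c1cc(=O)c(OC)c(-c2ccc(OCc3ccccc3)cc2)o1
F5 | step 5 | 2-[4-(benzyloxy)phenyl]-6,7-di-tert-butoxy-5,8-dihydroxy-3-methoxy-4H-chromen-4-one | COc1c(-c2ccc(OCc3ccccc3)cc2)oc2c(O)c(OC(C)(C)C)c(OC(C)(C)C)c(O)c2c1=O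
F6 | step 5 | 2-[4-(benzyloxy)phenyl]-6,7-di-tert-butoxy-3,5,8-trimethoxy-4H-chromen-4-one | COc1c(-c2ccc(OCc3ccccc3)cc2)oc2c(OC)c(OC(C)(C)C)c(OC(C)(C)C)c(OC)c2c1=O
F7 | step 5 | 2-[4-(benzyloxy)phenyl]-6,7-dihydroxy-3,5,8-trimethoxy-4H-chromen-4-one | COc1c(-c2ccc(OCc3ccccc3)cc2)oc2c(OC)c(O)c(O)c(OC)c2c1=O
F8 | step 5 | 7-(benzyloxy)-2-[4-(benzyloxy)phenyl]-6-hydroxy-3,5,8-trimethoxy-4H-chromen-4-one | COc1c(-c2ccc(OCc3ccccc3)cc2)oc2c(OC)c(OCc3ccccc3)c(O)c(OC)c2c1=O
F9 | step 4 | tetrabutylammonium 2-(tert-butoxy)-3,4-dioxocyclobut-1-en-1-olate | CC(C)(C)OC1=C([O-])C(=O)C1=O.CCCC[N+](CCCC)(CCCC)CCCC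
F10 | step 7 | 7-(benzyloxy)-2-[4-(benzyloxy)phenyl]-6-hydroxy-3-methoxy-4H-chromene-4,5,8-trione | COC1=C(c2ccc(OCc3ccccc3)cc2)OC2=C(C1=O)C(=O)C(O)=C(OCc1ccccc1)C2=O
A1 | alternative 1 | 1-[4-(benzyloxy)-2-hydroxy-3,5,6-trimethoxyphenyl]-2-methoxyethan-1-one | COCC(=O)c1c(O)c(OC)c(OCc2ccccc2)c(OC)c1OC
A2 | alternative 2 | 1-[4-(benzyloxy)-2,3,5,6-tetramethoxyphenyl]-3-[4-(benzyloxy)phenyl]prop-2-yn-1-one | COc1c(OC)c(C(=O)C#Cc2ccc(OCc3ccccc3)cc2)c(OC)c(OC)c1OCc1ccccc1
A3 | alternative 2 | 7-(benzyloxy)-2-[4-(benzyloxy)phenyl]-3-iodo-5,6,8-trimethoxy-4H-chromen-4-one | COc1c(OCc2ccccc2)c(OC)c2oc(-c3ccc(OCc4ccccc4)cc3)c(I)c(=O)c2c1OC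
A4 | alternative 3 | methyl 4-(benzyloxy)-3-(tert-butoxy)-2,5-dihydroxy-6-methoxybenzoate | COC(=O)c1c(O)c(OC(C)(C)C)c(OCc2ccccc2)c(O)c1OC
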